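**Retrosynthetic overview**
- The ten-membered carbocycle is closed last, by ring-closing metathesis at C1=C10 of an open triene that already carries every stereocentre.
- The cis-2,3-epoxide comes from a reagent-controlled (Z)-γ-chloroallylboration of a Z-enal (C2–C3 bond), and the side chain from esterification with (2R,3R)-epoxyangelic acid.
- Key bond C8–C9: an indium-metallated β-silyloxy-2-(bromomethyl)acrylate (a masked 2-formylacrylate whose formyl-derived carbon acts as donor) adds to a lactone aldehyde, giving the differentiated syn-8,9-diol and the C10 acrylate in one step.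
- The α-methylene-γ-lactone core comes from a butenolide by reduction and translactonisation (the Z-C4=C5 geometry is inherited from the butenolide ring); the butenolide comes from a Morita–Baylis–Hillman acetate and a 2-silyloxyfuran (C6–C7 bond).
- Ring order: butenolide (bought) → α-methylene-γ-lactone → oxirane → ten-membered ring.

Assumption: atom labels C1–C15 follow germacrane numbering of the target (C12 lactone carbonyl, C13 exocyclic methylene, C14 ester carbon, C15 methyl on C4); angelic acid and (+)-B-methoxydiisopinocampheylborane are taken as purchasable.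

**Route**

Step 1
Reactants: 1 methyl acrylate; 2 2,2-dimethoxyacetaldehyde
Product: 3 methyl 3-hydroxy-4,4-dimethoxy-2-methylidenebutanoate (racemic)
Conditions: DABCO (0.5 equiv), 1,4-dioxane–H2O (1:1), rt, 48 h
Reagents that add atoms: none
Why: Morita–Baylis–Hillman reaction of an activated α-alkoxy aldehyde; the carbinol centre may be racemic because it is erased and re-set in step 4.

Step 2
Reactants: 3 methyl 3-hydroxy-4,4-dimethoxy-2-methylidenebutanoate
Product: 4 methyl 3-acetoxy-4,4-dimethoxy-2-methylidenebutanoate (racemic)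
Conditions: Ac2O, DMAP (5 mol %), pyridine, 0 °C
Reagents that add atoms: acetic anhydride CC(=O)OC(C)=O
Why: Standard O-acetylation installs the allylic leaving group needed for Lewis-base allylic substitution.

Step 3
Reactants: 5 3-methylfuran-2(5H)-one
Product: 6 trimethyl[(3-methylfuran-2-yl)oxy]silane
Conditions: Me3SiOTf, Et3N, Et2O, 0 °C
Reagents that add atoms: trimethylsilyl trifluoromethanesulfonate C[Si](C)(C)OS(=O)(=O)C(F)(F)F
Why: Soft enolisation and O-silylation give the 2-silyloxyfuran, the γ-nucleophilic form of the butenolide.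

Step 4
Reactants: 4 methyl 3-acetoxy-4,4-dimethoxy-2-methylidenebutanoate; 6 trimethyl[(3-methylfuran-2-yl)oxy]silane
Product: 7 methyl 2-[(1S)-2,2-dimethoxy-1-[(2R)-4-methyl-5-oxo-2,5-dihydrofuran-2-yl]ethyl]prop-2-enoate
Conditions: (S)-N-[2'-(diphenylphosphanyl)-1,1'-binaphthalen-2-yl]acetamide (10 mol %), toluene, rt
Reagents that add atoms: none
Why: Phosphine-catalysed SN2'–SN2' allylic substitution of a Morita–Baylis–Hillman acetate by a 2-silyloxyfuran (vinylogous Mukaiyama-type γ-attack): the furanolate attacks C7 of the allylphosphonium in an endo, Diels–Alder-like arrangement inside the chiral amide–phosphine pocket, which sets C6 (R) and C7 (S) together and regenerates the 2-substituted acrylate; the catalyst antipode is used if induction on this substrate has the opposite sense.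

Step 5
Reactants: 7 methyl 2-[(1S)-2,2-dimethoxy-1-[(2R)-4-methyl-5-oxo-2,5-dihydrofuran-2-yl]ethyl]prop-2-enoate
Product: 10 (4S,5R)-4-(dimethoxymethyl)-5-[(1Z)-3-hydroxy-2-methylprop-1-en-1-yl]-3-methylideneoxolan-2-one, via lactol 8 (not isolated), via diol ester 9 (not isolated)
Conditions: i-Bu2AlH (1.15 equiv), CH2Cl2, −78 °C; MeOH, CeCl3·7H2O, NaBH4, −40 °C; acetone, then DBU (0.3 equiv), rt
Reagents that add atoms: none
Why: The lactone is reduced faster than the hindered acrylate ester, Luche reduction of the lactol (open Z-hydroxy-enal) gives the Z-ene-diol before it can aromatise to a furan, and the C6 alkoxide then lactonises onto the C12 ester (5-exo-trig translactonisation) to give the trans α-methylene-γ-lactone with C6/C7 untouched and the Z-olefin inherited from the butenolide ring.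

Step 6
Reactants: 11 methyl propanoate; 12 methyl formate
Product: 14 methyl (2E)-3-[(tert-butyldimethylsilyl)oxy]-2-methylprop-2-enoate, via sodium enolate 13 (not isolated)
Conditions: NaH, THF, 0 °C to rt; then t-BuMe2SiCl, 0 °C
Reagents that add atoms: tert-butyl(chloro)dimethylsilane CC(C)(C)[Si](C)(C)Cl
Why: Crossed Claisen formylation followed by O-silylation of the formyl-ester enolate gives the β-silyloxy acrylate, the E isomer being the thermodynamically preferred one.

Step 7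
Reactants: 14 methyl (2E)-3-[(tert-butyldimethylsilyl)oxy]-2-methylprop-2-enoate
Product: 15 methyl (2Z)-2-(bromomethyl)-3-[(tert-butyldimethylsilyl)oxy]prop-2-enoate
Conditions: NBS, AIBN (cat.), PhCF3, 80 °C
Reagents that add atoms: N-bromosuccinimide O=C1CCC(=O)N1Br
Why: Wohl–Ziegler allylic bromination of the methyl group, as practised on β-methoxyacrylates; the geometry is kept (only the CIP descriptor changes).

Step 8
Reactants: 10 (4S,5R)-4-(dimethoxymethyl)-5-[(1Z)-3-hydroxy-2-methylprop-1-en-1-yl]-3-methylideneoxolan-2-one; 15 methyl (2Z)-2-(bromomethyl)-3-[(tert-butyldimethylsilyl)oxy]prop-2-enoate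
Product: 17 methyl (3S,4S)-3-[(tert-butyldimethylsilyl)oxy]-4-hydroxy-4-[(2R,3R)-2-[(1Z)-3-hydroxy-2-methylprop-1-en-1-yl]-4-methylidene-5-oxooxolan-3-yl]-2-methylidenebutanoate, via aldehyde 16 (not isolated)
Conditions: Amberlyst-15, acetone–H2O (20:1), rt; filter; then In powder (1.5 equiv), 15 (1.5 equiv), THF–H2O (4:1), 0 °C to rt
Reagents that add atoms: water O
Why: Proposed new method: indium inserts into the allylic C–Br bond of 15 to give a 2-(methoxycarbonyl)-3-silyloxyallylindium, the metallo-homoenolate of a masked methyl 2-formylacrylate, whose formyl-derived carbon C9 (natively an acceptor) is delivered as a donor, with allylic transposition, to the acceptor carbon C8 of aldehyde 16; a closed chair (Zimmerman–Traxler) transition state with the silyloxy group cis to CH2In gives the syn (threo) 8,9-relationship, and Felkin–Anh attack anti to the C7–C11 bond (the electron-poor sp2 carbon as antiperiplanar group) gives 8S,9S, the closest known reactions being the indium- or zinc-mediated Barbier lactone synthesis with γ-substituted 2-(bromomethyl)acrylates and the α-hydroxyallylation of aldehydes with 3-bromopropenyl esters.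

Step 9
Reactants: 17 methyl (3S,4S)-3-[(tert-butyldimethylsilyl)oxy]-4-hydroxy-4-[(2R,3R)-2-[(1Z)-3-hydroxy-2-methylprop-1-en-1-yl]-4-methylidene-5-oxooxolan-3-yl]-2-methylidenebutanoate
Product: 18 methyl (3S,4S)-3-[(tert-butyldimethylsilyl)oxy]-4-hydroxy-2-methylidene-4-[(2R,3R)-4-methylidene-2-[(1Z)-2-methyl-3-oxoprop-1-en-1-yl]-5-oxooxolan-3-yl]butanoate
Conditions: MnO2 (activated, 15 equiv), CH2Cl2, rt
Reagents that add atoms: none
Why: MnO2 oxidises only the primary allylic alcohol (the C8 hydroxyl is not allylic, C9 is silylated) and keeps the Z geometry under neutral heterogeneous conditions.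

Step 10
Reactants: 19 angelic acid [(2Z)-2-methylbut-2-enoic acid]
Product: 20 (2Z)-2-methylbut-2-en-1-ol
Conditions: LiAlH4, Et2O, 0 °C
Reagents that add atoms: none
Why: Hydride 1,2-reduction of the conjugated acid to the allylic alcohol with retention of olefin geometry.

Step 11
Reactants: 20 (2Z)-2-methylbut-2-en-1-ol
Product: 21 [(2S,3R)-2,3-dimethyloxiran-2-yl]methanol
Conditions: Ti(Oi-Pr)4 (10 mol %), L-(+)-diisopropyl tartrate (12 mol %), t-BuOOH, 4 Å molecular sieves, CH2Cl2, −20 °C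
Reagents that add atoms: tert-butyl hydroperoxide CC(C)(C)OO
Why: Sharpless asymmetric epoxidation; the L-(+)-tartrate complex delivers oxygen syn to the face that gives the (2S,3R) epoxy alcohol.

Step 12
Reactants: 21 [(2S,3R)-2,3-dimethyloxiran-2-yl]methanol
Product: 22 (2R,3R)-2,3-dimethyloxirane-2-carboxylic acid
Conditions: RuCl3·H2O (2 mol %), NaIO4, MeCN–EtOAc–H2O, 0 °C to rt
Reagents that add atoms: sodium periodate [Na+].[O-]I(=O)(=O)=O; water O
Why: Catalytic RuO4 oxidation of the primary alcohol to the acid leaves the epoxide intact; the C2 descriptor changes from S to R only because the CIP priorities change.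

Step 13
Reactants: 18 methyl (3S,4S)-3-[(tert-butyldimethylsilyl)oxy]-4-hydroxy-2-methylidene-4-[(2R,3R)-4-methylidene-2-[(1Z)-2-methyl-3-oxoprop-1-en-1-yl]-5-oxooxolan-3-yl]butanoate; 22 (2R,3R)-2,3-dimethyloxirane-2-carboxylic acid
Product: 24 (1S,2S)-2-[(tert-butyldimethylsilyl)oxy]-3-(methoxycarbonyl)-1-[(2R,3S)-4-methylidene-2-[(1Z)-2-methyl-3-oxoprop-1-en-1-yl]-5-oxooxolan-3-yl]but-3-en-1-yl (2R,3R)-2,3-dimethyloxirane-2-carboxylate, via mixed anhydride 23 (not isolated)
Conditions: 2,4,6-trichlorobenzoyl chloride, Et3N, toluene, rt; then 18, DMAP (0.3 equiv), rt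
Reagents that add atoms: none
Why: Yamaguchi esterification of the only free hydroxyl (C8) with retention at every centre; acylating at once also prevents the γ-hydroxy ester from lactonising onto C14.

Step 14
Reactants: 24 (1S,2S)-2-[(tert-butyldimethylsilyl)oxy]-3-(methoxycarbonyl)-1-[(2R,3S)-4-methylidene-2-[(1Z)-2-methyl-3-oxoprop-1-en-1-yl]-5-oxooxolan-3-yl]but-3-en-1-yl (2R,3R)-2,3-dimethyloxirane-2-carboxylate
Product: 26 (1S,2S)-2-[(tert-butyldimethylsilyl)oxy]-1-[(2R,3S)-2-[(1Z)-2-[(2S,3R)-3-ethenyloxiran-2-yl]prop-1-en-1-yl]-4-methylidene-5-oxooxolan-3-yl]-3-(methoxycarbonyl)but-3-en-1-yl (2R,3R)-2,3-dimethyloxirane-2-carboxylate, via chlorohydrin 25 (not isolated)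
Conditions: allyl chloride, LiN(c-C6H11)2, (+)-B-methoxydiisopinocampheylborane (from (−)-α-pinene), Et2O, −95 °C; BF3·OEt2, then 24, −95 °C; HOCH2CH2NH2, rt; DBU, CH2Cl2, rt
Reagents that add atoms: allyl chloride C=CCCl
Why: Brown-type asymmetric (Z)-γ-chloroallylboration, in which the α-chloroallyl carbanion makes the future epoxide carbon C2 a donor toward the aldehyde carbon C3: the closed chair transition state gives the syn chlorohydrin, the isopinocampheyl groups direct attack to the Re face of the aldehyde (3S), and DBU closes the oxirane with inversion at C2 to the cis-(2R,3S) vinyl epoxide.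

Step 15
Reactants: 26 (1S,2S)-2-[(tert-butyldimethylsilyl)oxy]-1-[(2R,3S)-2-[(1Z)-2-[(2S,3R)-3-ethenyloxiran-2-yl]prop-1-en-1-yl]-4-methylidene-5-oxooxolan-3-yl]-3-(methoxycarbonyl)but-3-en-1-yl (2R,3R)-2,3-dimethyloxirane-2-carboxylate
Product: 27 (1S,2S)-1-[(2R,3S)-2-[(1Z)-2-[(2S,3R)-3-ethenyloxiran-2-yl]prop-1-en-1-yl]-4-methylidene-5-oxooxolan-3-yl]-2-hydroxy-3-(methoxycarbonyl)but-3-en-1-yl (2R,3R)-2,3-dimethyloxirane-2-carboxylate
Conditions: HF·pyridine, pyridine, THF, 0 °C to rt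
Reagents that add atoms: none
Why: Buffered fluoride cleavage of the silyl ether is non-basic, so the C8 ester does not migrate to O9 and the epoxides and Michael acceptors survive.

Step 16
Reactants: 27 (1S,2S)-1-[(2R,3S)-2-[(1Z)-2-[(2S,3R)-3-ethenyloxiran-2-yl]prop-1-en-1-yl]-4-methylidene-5-oxooxolan-3-yl]-2-hydroxy-3-(methoxycarbonyl)but-3-en-1-yl (2R,3R)-2,3-dimethyloxirane-2-carboxylate
Product: 28 CNP0291485.1, methyl (2R,3S,6R,7S,8S,9S)-2,3-epoxy-8-[(2R,3R)-2,3-epoxy-2-methylbutanoyloxy]-9-hydroxy-germacra-1(10)E,4Z,11(13)-trien-6,12-olid-14-oate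
Conditions: second-generation Hoveyda–Grubbs catalyst (20 mol %), 1,4-benzoquinone (40 mol %), toluene (0.5 mM), 80 °C
Reagents that add atoms: none
Why: Ring-closing metathesis with loading on the vinyl-epoxide terminus and closure on the C10 acrylate (helped by the free allylic C9 hydroxyl); the ten-membered ring only accommodates C2 cis to C9 across C1=C10, which is the required E descriptor.

**Compound list**

1 | methyl acrylate | C=CC(=O)OC | starting material
2 | 2,2-dimethoxyacetaldehyde | COC(OC)C=O | starting material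
3 | methyl 3-hydroxy-4,4-dimethoxy-2-methylidenebutanoate (racemic) | C=C(C(=O)OC)C(O)C(OC)OC | intermediate
4 | methyl 3-acetoxy-4,4-dimethoxy-2-methylidenebutanoate (racemic) | C=C(C(=O)OC)C(OC(C)=O)C(OC)OC | intermediate
5 | 3-methylfuran-2(5H)-one | CC1=CCOC1=O | starting material
6 | trimethyl[(3-methylfuran-2-yl)oxy]silane | Cc1ccoc1O[Si](C)(C)C | intermediate
7 | methyl 2-[(1S)-2,2-dimethoxy-1-[(2R)-4-methyl-5-oxo-2,5-dihydrofuran-2-yl]ethyl]prop-2-enoate | COC(=O)C(=C)[C@@H]([C@@H]1OC(=O)C(C)=C1)C(OC)OC | intermediate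
8 | methyl 2-[(1S)-1-[(2R)-5-hydroxy-4-methyl-2,5-dihydrofuran-2-yl]-2,2-dimethoxyethyl]prop-2-enoate (lactol, anomers) | COC(=O)C(=C)[C@@H]([C@@H]1OC(O)C(C)=C1)C(OC)OC | intermediate
9 | methyl (3S,4R,5Z)-3-(dimethoxymethyl)-4,7-dihydroxy-6-methyl-2-methylidenehept-5-enoate | COC(=O)C(=C)[C@@H]([C@H](O)/C=C(/C)CO)C(OC)OC | intermediate
10 | (4S,5R)-4-(dimethoxymethyl)-5-[(1Z)-3-hydroxy-2-methylprop-1-en-1-yl]-3-methylideneoxolan-2-one | C=C1C(=O)O[C@H](/C=C(/C)CO)[C@H]1C(OC)OC | intermediate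
11 | methyl propanoate | CCC(=O)OC | starting material
12 | methyl formate | COC=O | starting material
13 | sodium 3-methoxy-2-methyl-3-oxoprop-1-en-1-olate | [Na+].[O-]C=C(C)C(=O)OC | intermediate
14 | methyl (2E)-3-[(tert-butyldimethylsilyl)oxy]-2-methylprop-2-enoate | COC(=O)/C(C)=C/O[Si](C)(C)C(C)(C)C | intermediate
15 | methyl (2Z)-2-(bromomethyl)-3-[(tert-butyldimethylsilyl)oxy]prop-2-enoate | COC(=O)/C(CBr)=C/O[Si](C)(C)C(C)(C)C | intermediate
16 | (2R,3S)-2-[(1Z)-3-hydroxy-2-methylprop-1-en-1-yl]-4-methylidene-5-oxooxolane-3-carbaldehyde | C=C1C(=O)O[C@H](/C=C(/C)CO)[C@H]1C=O | intermediate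
17 | methyl (3S,4S)-3-[(tert-butyldimethylsilyl)oxy]-4-hydroxy-4-[(2R,3R)-2-[(1Z)-3-hydroxy-2-methylprop-1-en-1-yl]-4-methylidene-5-oxooxolan-3-yl]-2-methylidenebutanoate | C=C1C(=O)O[C@H](/C=C(/C)CO)[C@H]1[C@H](O)[C@@H](O[Si](C)(C)C(C)(C)C)C(=C)C(=O)OC | intermediate
18 | methyl (3S,4S)-3-[(tert-butyldimethylsilyl)oxy]-4-hydroxy-2-methylidene-4-[(2R,3R)-4-methylidene-2-[(1Z)-2-methyl-3-oxoprop-1-en-1-yl]-5-oxooxolan-3-yl]butanoate | C=C1C(=O)O[C@H](/C=C(/C)C=O)[C@H]1[C@H](O)[C@@H](O[Si](C)(C)C(C)(C)C)C(=C)C(=O)OC | intermediate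
19 | angelic acid, (2Z)-2-methylbut-2-enoic acid | C/C=C(/C)C(=O)O | starting material
20 | (2Z)-2-methylbut-2-en-1-ol | C/C=C(/C)CO | intermediate
21 | [(2S,3R)-2,3-dimethyloxiran-2-yl]methanol | OC[C@]1(C)O[C@@H]1C | intermediate
22 | (2R,3R)-2,3-dimethyloxirane-2-carboxylic acid | OC(=O)[C@]1(C)O[C@@H]1C | intermediate
23 | (2R,3R)-2,3-dimethyloxirane-2-carboxylic 2,4,6-trichlorobenzoic anhydride | O=C(OC(=O)[C@]1(C)O[C@@H]1C)c1c(Cl)cc(Cl)cc1Cl | intermediate
24 | (1S,2S)-2-[(tert-butyldimethylsilyl)oxy]-3-(methoxycarbonyl)-1-[(2R,3S)-4-methylidene-2-[(1Z)-2-methyl-3-oxoprop-1-en-1-yl]-5-oxooxolan-3-yl]but-3-en-1-yl (2R,3R)-2,3-dimethyloxirane-2-carboxylate | C=C1C(=O)O[C@H](/C=C(/C)C=O)[C@H]1[C@H](OC(=O)[C@]2(C)O[C@@H]2C)[C@@H](O[Si](C)(C)C(C)(C)C)C(=C)C(=O)OC | intermediate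
25 | (1S,2S)-2-[(tert-butyldimethylsilyl)oxy]-1-[(2R,3S)-2-[(1Z,3S,4S)-4-chloro-3-hydroxy-2-methylhexa-1,5-dien-1-yl]-4-methylidene-5-oxooxolan-3-yl]-3-(methoxycarbonyl)but-3-en-1-yl (2R,3R)-2,3-dimethyloxirane-2-carboxylate | C=C1C(=O)O[C@H](/C=C(/C)[C@H](O)[C@@H](Cl)C=C)[C@H]1[C@H](OC(=O)[C@]2(C)O[C@@H]2C)[C@@H](O[Si](C)(C)C(C)(C)C)C(=C)C(=O)OC | intermediate
26 | (1S,2S)-2-[(tert-butyldimethylsilyl)oxy]-1-[(2R,3S)-2-[(1Z)-2-[(2S,3R)-3-ethenyloxiran-2-yl]prop-1-en-1-yl]-4-methylidene-5-oxooxolan-3-yl]-3-(methoxycarbonyl)but-3-en-1-yl (2R,3R)-2,3-dimethyloxirane-2-carboxylate | C=C1C(=O)O[C@H](/C=C(/C)[C@@H]2O[C@@H]2C=C)[C@H]1[C@H](OC(=O)[C@]2(C)O[C@@H]2C)[C@@H](O[Si](C)(C)C(C)(C)C)C(=C)C(=O)OC | intermediate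
27 | (1S,2S)-1-[(2R,3S)-2-[(1Z)-2-[(2S,3R)-3-ethenyloxiran-2-yl]prop-1-en-1-yl]-4-methylidene-5-oxooxolan-3-yl]-2-hydroxy-3-(methoxycarbonyl)but-3-en-1-yl (2R,3R)-2,3-dimethyloxirane-2-carboxylate | C=C1C(=O)O[C@H](/C=C(/C)[C@@H]2O[C@@H]2C=C)[C@H]1[C@H](OC(=O)[C@]2(C)O[C@@H]2C)[C@@H](O)C(=C)C(=O)OC | intermediate
28 | CNP0291485.1, methyl (2R,3S,6R,7S,8S,9S)-2,3-epoxy-8-[(2R,3R)-2,3-epoxy-2-methylbutanoyloxy]-9-hydroxy-germacra-1(10)E,4Z,11(13)-trien-6,12-olid-14-oate | C=C1C(=O)O[C@@H]2/C=C(/C)[C@@H]3O[C@@H]3/C=C(/C(=O)OC)[C@H](O)[C@@H](OC(=O)[C@]3(C)O[C@@H]3C)[C@@H]12 | target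

**Step count**
Total: 16 steps. Longest linear sequence: 10 steps (steps 1, 2, 4, 5, 8, 9, 13, 14, 15, 16).

**Three steps most likely to fail**

Step 8 (key coupling). Aldehyde 16 can isomerise to the conjugated 4-formyl-3-methylbutenolide, the silyl enol ether of 15 can hydrolyse, and facial control at C8 rests on a Felkin–Anh argument. Fallback, from 7 back to 24: the coupling is moved to the butenolide stage and the lactone is made afterwards by lactol translactonisation. Acetal hydrolysis of 7 (Amberlyst-15, wet acetone) gives methyl 2-[(1S)-1-[(2R)-4-methyl-5-oxo-2,5-dihydrofuran-2-yl]-2-oxoethyl]prop-2-enoate F1, whose aldehyde sits on an acyclic carbon with no exocyclic lactone olefin to isomerise. Indium coupling of this with 15 gives the butenolide diol monosilyl ether F2, and Yamaguchi esterification with 22 gives the butenolide epoxyangelate F3. i-Bu2AlH at −78 °C then reduces the butenolide to the lactol F4. DBU opens the lactol, and the C6 alkoxide lactonises onto the C12 methyl ester, releasing the Z-enal and rejoining the route at 24. This also removes the NaBH4/MnO2 redox pair, at the price of a less selective hydride reduction.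

Step 16 (ring closure). A trisubstituted, electron-poor olefin must form in a ten-membered ring, and the α-methylene lactone is a competing 1,1-disubstituted olefin that would give an eight-membered ring. Fallback, from 27 back to 28: Me2NH (THF, 0 °C) adds to the strained α-methylene lactone to give the C13 dimethylamino Mannich base F5. As its toluenesulfonate salt this has only the C10 acrylate left as a partner, so metathesis under the same catalyst can only give the macrocyclic Mannich base F6. MeI followed by NaHCO3 (quaternisation, E1cB elimination) restores the exocyclic methylene and returns to the route at 28.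

Step 4 (C6/C7 stereocontrol). Diastereo- and enantioselectivity are untested for an aliphatic, acetal-bearing acetate with an α-methyl silyloxyfuran. Fallback, from 6 back to 7, by iminium catalysis instead of phosphine catalysis: 6 and commercial (E)-4,4-dimethoxybut-2-enal undergo an organocatalytic Mukaiyama–Michael addition with (2R,5R)-5-benzyl-2-tert-butyl-3-methylimidazolidin-4-one 2,4-dinitrobenzoate to give (3S)-4,4-dimethoxy-3-[(2R)-4-methyl-5-oxo-2,5-dihydrofuran-2-yl]butanal F7. Its α-methylenation (aqueous CH2O, pyrrolidine, propanoic acid) gives the 2-substituted acrolein F8, Pinnick oxidation (NaClO2, NaH2PO4, 2-methylbut-2-ene) gives the acrylic acid F9, and Me3SiCHN2 in MeOH returns to the route at 7.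

**Further compounds**

F1 | step 8 | methyl 2-[(1S)-1-[(2R)-4-methyl-5-oxo-2,5-dihydrofuran-2-yl]-2-oxoethyl]prop-2-enoate | COC(=O)C(=C)[C@@H]([C@@H]1OC(=O)C(C)=C1)C=O
F2 | step 8 | dimethyl (3S,4S,5R)-3-[(tert-butyldimethylsilyl)oxy]-4-hydroxy-2,6-dimethylidene-5-[(2R)-4-methyl-5-oxo-2,5-dihydrofuran-2-yl]heptanedioate | COC(=O)C(=C)[C@@H]([C@@H]1OC(=O)C(C)=C1)[C@H](O)[C@@H](O[Si](C)(C)C(C)(C)C)C(=C)C(=O)OC
F3 | step 8 | dimethyl (3S,4S,5S)-3-[(tert-butyldimethylsilyl)oxy]-4-{[(2R,3R)-2,3-dimethyloxiran-2-yl]carbonyloxy}-2,6-dimethylidene-5-[(2R)-4-methyl-5-oxo-2,5-dihydrofuran-2-yl]heptanedioate | COC(=O)C(=C)[C@@H]([C@@H]1OC(=O)C(C)=C1)[C@H](OC(=O)[C@]1(C)O[C@@H]1C)[C@@H](O[Si](C)(C)C(C)(C)C)C(=C)C(=O)OC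
F4 | step 8 | dimethyl (3S,4S,5S)-3-[(tert-butyldimethylsilyl)oxy]-4-{[(2R,3R)-2,3-dimethyloxiran-2-yl]carbonyloxy}-5-[(2R)-5-hydroxy-4-methyl-2,5-dihydrofuran-2-yl]-2,6-dimethylideneheptanedioate (lactol, anomers) | COC(=O)C(=C)[C@@H]([C@@H]1OC(O)C(C)=C1)[C@H](OC(=O)[C@]1(C)O[C@@H]1C)[C@@H](O[Si](C)(C)C(C)(C)C)C(=C)C(=O)OC
F5 | step 16 | 13-(dimethylamino)-11,13-dihydro derivative of 27 (C11 epimers) | CN(C)CC1C(=O)O[C@H](/C=C(/C)[C@@H]2O[C@@H]2C=C)[C@H]1[C@H](OC(=O)[C@]2(C)O[C@@H]2C)[C@@H](O)C(=C)C(=O)OC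
F6 | step 16 | 13-(dimethylamino)-11,13-dihydro derivative of 28 (C11 epimers) | CN(C)CC1C(=O)O[C@@H]2/C=C(/C)[C@@H]3O[C@@H]3/C=C(/C(=O)OC)[C@H](O)[C@@H](OC(=O)[C@]3(C)O[C@@H]3C)[C@@H]12
F7 | step 4 | (3S)-4,4-dimethoxy-3-[(2R)-4-methyl-5-oxo-2,5-dihydrofuran-2-yl]butanal | O=CC[C@@H]([C@@H]1OC(=O)C(C)=C1)C(OC)OC
F8 | step 4 | 2-[(1S)-2,2-dimethoxy-1-[(2R)-4-methyl-5-oxo-2,5-dihydrofuran-2-yl]ethyl]prop-2-enal | O=CC(=C)[C@@H]([C@@H]1OC(=O)C(C)=C1)C(OC)OC
F9 | step 4 | 2-[(1S)-2,2-dimethoxy-1-[(2R)-4-methyl-5-oxo-2,5-dihydrofuran-2-yl]ethyl]prop-2-enoic acid | OC(=O)C(=C)[C@@H]([C@@H]1OC(=O)C(C)=C1)C(OC)OC
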